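**Retrosynthetic overview**

1. Target 26 ⇐ triol 25 by acetylation at O7 and O15 only (the axial 6β-OH is shielded by the C4β and C10 methyl groups). 25 ⇐ enol triflate 19 + alkylborane 23 by B-alkyl Suzuki coupling (C9–C11), with the side chain taken from (Z)-3-methylpent-2-en-4-yn-1-ol.
2. 19 ⇐ ene-dione 14 by conjugate reduction/enolate triflation (fixes the C8=C9 alkene), C7 hydroxylation and C6 reduction, both from the α face. 14 ⇐ enone 13 by γ-oxidation.
3. 13 ⇐ aldol adduct 9 by removal of the two handles left by the key step (C1–OH and C2–CHO): dehydration, decarbonylation, hydrogenation.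
4. Key disconnection: ring A is closed last, onto ring B taken from (R)-carvone, by an iron-hydride HAT-initiated radical conjugate addition/aldol annulation of keto aldehyde 6 with acrolein (C3–C4 by radical addition, then C1–C2 by aldol). The enabling feature is that the isopropenyl group on C5 (its central carbon becomes C4) and the formyl group (C1) on the quaternary C10 sit trans on adjacent carbons of ring B, i.e. a γ,δ-unsaturated aldehyde.
5. 6 ⇐ (R)-carvone (C5 stereocentre kept) by α′-methylation, hydroxymethylation anti to the isopropenyl group (sets C10) and oxidation. Ring order: B (from carvone), then A (step 4).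

Key step: step 4

Assumption: positions are given in labdane numbering (C1–C10 ring carbons, C11–C16 side chain) from compound 8 onwards and in the F compounds (compounds 1–6 use cyclohexenone locants), α is the face opposite the C10 methyl group, every bicyclic compound is trans-fused (5α-H, 10β-CH3), and the target is read as (13Z)-labda-8,13-diene-6β,7α,15-triol 7,15-diacetate.

**Route**

Step 1
Reactants: 1 (R)-(−)-carvone
Product: 3 6-methylcarvone [(5R)-2,6-dimethyl-5-(prop-1-en-2-yl)cyclohex-2-en-1-one; C6 epimers], via lithium dienolate 2 (not isolated)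
Conditions: LiN(i-Pr)2, THF, −78 °C; MeI, −78 to 0 °C
Reagents that add atoms: iodomethane, CI
Why: Kinetic α′-deprotonation of the enone gives the cross-conjugated dienolate, which is C-methylated (enolate alkylation); the new centre is planarised again in step 2, so its configuration does not matter.

Step 2
Reactants: 3 6-methylcarvone
Product: 5 (5S,6R)-6-(hydroxymethyl)-2,6-dimethyl-5-(prop-1-en-2-yl)cyclohex-2-en-1-one (CH2OH trans to isopropenyl), via lithium enolate 4 (not isolated)
Conditions: LiN(i-Pr)2, THF, −78 °C; CH2O (monomer gas from cracked paraformaldehyde), −78 °C; NH4Cl (aq), −78 °C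
Reagents that add atoms: formaldehyde, C=O
Why: Aldol addition of the tetrasubstituted enolate to formaldehyde should occur anti to the neighbouring isopropenyl group (pseudoaxial to avoid A(1,2) strain with the enolate methyl), which sets the quaternary C10 with CH2OH trans and CH3 cis to the C5 substituent, as the trans ring fusion requires.

Step 3
Reactants: 5 hydroxymethyl ketone
Product: 6 (1R,6S)-1,3-dimethyl-2-oxo-6-(prop-1-en-2-yl)cyclohex-3-ene-1-carbaldehyde (CHO trans to isopropenyl)
Conditions: Dess–Martin periodinane, NaHCO3, CH2Cl2, 0 °C to rt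
Reagents that add atoms: none
Why: Dess–Martin oxidation of the neopentyl primary alcohol under buffered, non-nucleophilic conditions should give the non-enolisable β-keto aldehyde without retro-aldol cleavage or deformylation.

Step 4
Reactants: 6 keto aldehyde; 7 acrolein
Product: 9 1-hydroxy-4,4,8,10-tetramethyl-9-oxo-trans-decal-7-ene-2-carbaldehyde (C1/C2 diastereomer mixture), via iron enolate 8 (not isolated)
Conditions: Fe(acac)3 (30 mol%), PhSiH3, acrolein (3 equiv), EtOH/(CH2OH)2, 0 °C to rt
Reagents that add atoms: none
Why: Iron hydride formed from Fe(acac)3 and PhSiH3 transfers a hydrogen atom to the CH2 terminus of the electron-rich 1,1-disubstituted isopropenyl alkene (Markovnikov HAT) to give the tertiary C4 radical, which adds to acrolein (C3–C4); the α-formyl radical is reduced by divalent iron to enolate 8, which closes on the C1 aldehyde (C1–C2), and the aldolate is protonated by ethanol. The closest known reaction type is the iron-hydride HAT-initiated radical conjugate addition/aldol (radical–polar crossover) annulation of γ,δ-unsaturated aldehydes with enals and enones, an extension of the Fe(acac)3/PhSiH3 reductive olefin coupling. Ring A closes by a 6-(enolexo)-exo-trig aldol and is trans-fused because the C5 and C10 substituents it joins are already trans-diequatorial on ring B. No stereocentre of the target is created here (C4 becomes the gem-dimethyl carbon, C5 and C10 are untouched), and the uncontrolled C1/C2 centres are erased in steps 5–7. The step needs HAT to the isopropenyl group and not to the conjugated trisubstituted enone (iron-hydride HAT favours electron-rich alkenes), intermolecular capture by acrolein (the radical cannot cyclise onto C1, C9 or the enone without forming a 3- or 4-membered ring), and aldol at the aldehyde and not at the C9 ketone (the more electrophilic carbonyl).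

Step 5
Reactants: 9 aldol adduct
Product: 11 4,4,8,10-tetramethyl-9-oxo-trans-decal-1,7-diene-2-carbaldehyde, via mesylate 10 (not isolated)
Conditions: MsCl, Et3N, CH2Cl2, 0 °C; then DBU, rt
Reagents that add atoms: none
Why: Mesylation followed by E1cB elimination through the aldehyde enolate (C2–H is the only β-hydrogen, C10 is quaternary) should converge both diastereomers to the enal and avoids a free alkoxide that could trigger retro-aldol cleavage.

Step 6
Reactants: 11 enal
Product: 12 4,4,8,10-tetramethyl-trans-decal-1,7-dien-9-one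
Conditions: RhCl(PPh3)3 (1.1 equiv), PhCN, 130 °C
Reagents that add atoms: none
Why: Tsuji–Wilkinson decarbonylation (oxidative addition of monovalent rhodium into the formyl C–H bond, CO extrusion, C–H reductive elimination) should replace CHO by H on C2 and leave the ring-B enone untouched.

Step 7
Reactants: 12 dienone
Product: 13 (4aS,8aS)-2,5,5,8a-tetramethyl-4a,5,6,7,8,8a-hexahydronaphthalen-1(4H)-one (4,4,8,10-tetramethyl-trans-decal-7-en-9-one)
Conditions: H2 (3 atm), RhCl(PPh3)3 (5 mol%), benzene/EtOH, rt
Reagents that add atoms: none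
Why: Homogeneous hydrogenation with RhCl(PPh3)3 should saturate the unconjugated cis-disubstituted C1=C2 alkene and spare the trisubstituted conjugated C7=C8 alkene; no stereocentre is formed.

Step 8
Reactants: 13 bicyclic enone
Product: 14 4,4,8,10-tetramethyl-trans-decal-7-ene-6,9-dione
Conditions: Rh2(cap)4 (dirhodium tetracaprolactamate, 1 mol%), t-BuOOH (70% aq, 5 equiv), ClCH2CH2Cl, 40 °C
Reagents that add atoms: tert-butyl hydroperoxide, CC(C)(C)OO
Why: Allylic oxidation by hydrogen abstraction at the γ-CH2 (C6, the only secondary allylic position of the enone), peroxide formation and elimination should give the ene-1,4-dione, and the neutral conditions keep the now enolisable C5 centre trans.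

Step 9
Reactants: 14 ene-dione
Product: 16 4,4,8,10-tetramethyl-6-oxo-trans-decal-8-en-9-yl trifluoromethanesulfonate, via lithium enolate 15 (not isolated)
Conditions: LiBH(s-Bu)3 (1.05 equiv), THF, −78 °C; Comins' reagent, −78 to 0 °C
Reagents that add atoms: Comins' reagent [N-(5-chloropyridin-2-yl)bis(trifluoromethanesulfonimide)], FC(F)(F)S(=O)(=O)N(c1ccc(Cl)cn1)S(=O)(=O)C(F)(F)F
Why: The bulky hydride should add 1,4 to the doubly activated alkene at its unsubstituted carbon C7 (C8 carries the methyl), which gives the C9 enolate regiospecifically, and O-sulfonylation fixes the C8=C9 double bond as the enol triflate (reductive enolate triflation).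

Step 10
Reactants: 16 keto triflate
Product: 18 7α-hydroxy-4,4,8,10-tetramethyl-6-oxo-trans-decal-8-en-9-yl trifluoromethanesulfonate, via potassium dienolate 17 (not isolated)
Conditions: KN(SiMe3)2, THF, −78 °C; 2-(phenylsulfonyl)-3-phenyloxaziridine, −78 °C; NH4Cl (aq)
Reagents that add atoms: 2-(phenylsulfonyl)-3-phenyloxaziridine, O=S(=O)(N1OC1c1ccccc1)c1ccccc1
Why: Kinetic deprotonation at the doubly activated C7 (allylic and α to the C6 ketone) gives the dienolate, which should be hydroxylated at its α-carbon (Davis oxidation) from the α face, the axial trajectory away from the C10 and C4β methyl groups that shield the β face, setting 7α-OH.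

Step 11
Reactants: 18 hydroxy ketone
Product: 19 6β,7α-dihydroxy-4,4,8,10-tetramethyl-trans-decal-8-en-9-yl trifluoromethanesulfonate
Conditions: NaBH4, MeOH, −20 °C
Reagents that add atoms: none
Why: Hydride should attack the C6 ketone from the α face because the β face is blocked by the syn-axial C10 and C4β methyl groups (and borohydride bound to the 7α-OH delivers from the same face), giving the axial 6β-alcohol trans to the 7α-OH.

Step 12
Reactants: 20 (Z)-3-methylpent-2-en-4-yn-1-ol
Product: 21 (Z)-tert-butyldimethyl[(3-methylpent-2-en-4-yn-1-yl)oxy]silane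
Conditions: TBSCl, imidazole, CH2Cl2, rt
Reagents that add atoms: tert-butyldimethylsilyl chloride, CC(C)(C)[Si](C)(C)Cl
Why: Standard silylation of the primary allylic alcohol, which leaves the Z geometry of the commercial enynol untouched.

Step 13
Reactants: 21 silyl enyne
Product: 22 (Z)-tert-butyldimethyl[(3-methylpenta-2,4-dien-1-yl)oxy]silane
Conditions: H2 (1 atm), Pd/CaCO3 poisoned with Pb(OAc)2 (Lindlar catalyst), quinoline, hexane, rt
Reagents that add atoms: none
Why: Lindlar semihydrogenation should stop at the alkene for the terminal alkyne and neither reduce nor isomerise the trisubstituted Z-alkene.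

Step 14
Reactants: 19 diol triflate; 22 silyl diene
Product: 24 (13Z)-15-(tert-butyldimethylsilyloxy)labda-8,13-diene-6β,7α-diol, via alkylborane 23 (not isolated)
Conditions: 22, 9-BBN-H, THF, 0 °C to rt; then 19, Pd(dppf)Cl2 (10 mol%), AsPh3, Cs2CO3, DMF/THF/H2O, rt to 45 °C
Reagents that add atoms: none
Why: 9-BBN should add anti-Markovnikov to the monosubstituted terminus of the diene only, and the primary alkylborane is then joined to C9 by B-alkyl Suzuki–Miyaura coupling (oxidative addition of zerovalent palladium into the C9–OTf bond, transmetalation, reductive elimination) with retention of both alkenes; the free diol is tolerated.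

Step 15
Reactants: 24 silyl ether
Product: 25 (13Z)-labda-8,13-diene-6β,7α,15-triol
Conditions: Bu4NF, THF, 0 °C to rt
Reagents that add atoms: none
Why: Fluoride-induced cleavage of the primary silyl ether, at a stage where the molecule carries no base-sensitive group.

Step 16
Reactants: 25 triol
Product: 26 (13Z)-labda-8,13-diene-6β,7α,15-triol 7,15-diacetate (target)
Conditions: Ac2O (2.2 equiv), pyridine, DMAP (cat.), CH2Cl2, 0 °C
Reagents that add atoms: acetic anhydride, CC(=O)OC(C)=O
Why: Acylation should discriminate by steric access: the primary C15 and allylic C7 hydroxyls are acetylated, whereas the axial 6β-OH, 1,3-diaxial to the C10 and C4β methyl groups, stays free, and the trans-diaxial arrangement excludes acyl migration.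

**Compound list**

1 | (R)-(−)-carvone | CC1=CC[C@H](CC1=O)C(C)=C | starting material
2 | lithium dienolate of carvone | CC1=CC[C@H](C=C1O[Li])C(C)=C | intermediate (not isolated)
3 | 6-methylcarvone, (5R), C6 epimers | CC1=CC[C@H](C(C)C1=O)C(C)=C | intermediate
4 | lithium enolate of 3 | CC1=CC[C@H](C(C)=C1O[Li])C(C)=C | intermediate (not isolated)
5 | (5S,6R)-6-(hydroxymethyl)-2,6-dimethyl-5-(prop-1-en-2-yl)cyclohex-2-en-1-one | O=C1C(C)=CC[C@@H](C(C)=C)[C@]1(C)CO | intermediate
6 | (1R,6S)-1,3-dimethyl-2-oxo-6-(prop-1-en-2-yl)cyclohex-3-ene-1-carbaldehyde | O=C1C(C)=CC[C@@H](C(C)=C)[C@]1(C)C=O | intermediate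
7 | acrolein | C=CC=O | starting material
8 | iron enolate of the radical adduct (drawn as the free enolate anion) | O=C1C(C)=CC[C@@H](C(C)(C)CC=C[O-])[C@]1(C)C=O | intermediate (not isolated)
9 | 1-hydroxy-4,4,8,10-tetramethyl-9-oxo-trans-decal-7-ene-2-carbaldehyde (C1/C2 mixture) | O=C1C(C)=CC[C@H]2C(C)(C)CC(C=O)C(O)[C@]12C | intermediate
10 | C1 mesylate of 9 | O=C1C(C)=CC[C@H]2C(C)(C)CC(C=O)C(OS(C)(=O)=O)[C@]12C | intermediate (not isolated)
11 | 4,4,8,10-tetramethyl-9-oxo-trans-decal-1,7-diene-2-carbaldehyde | O=C1C(C)=CC[C@H]2C(C)(C)CC(C=O)=C[C@]12C | intermediate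
12 | 4,4,8,10-tetramethyl-trans-decal-1,7-dien-9-one | O=C1C(C)=CC[C@H]2C(C)(C)CC=C[C@]12C | intermediate
13 | (4aS,8aS)-2,5,5,8a-tetramethyl-4a,5,6,7,8,8a-hexahydronaphthalen-1(4H)-one | O=C1C(C)=CC[C@H]2C(C)(C)CCC[C@]12C | intermediate
14 | 4,4,8,10-tetramethyl-trans-decal-7-ene-6,9-dione | O=C1C(C)=CC(=O)[C@H]2C(C)(C)CCC[C@]12C | intermediate
15 | lithium C9 enolate of the 7,8-dihydro dione | [Li]OC1=C(C)CC(=O)[C@H]2C(C)(C)CCC[C@]12C | intermediate (not isolated)
16 | 4,4,8,10-tetramethyl-6-oxo-trans-decal-8-en-9-yl triflate | FC(F)(F)S(=O)(=O)OC1=C(C)CC(=O)[C@H]2C(C)(C)CCC[C@]12C | intermediate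
17 | potassium dienolate of 16 | FC(F)(F)S(=O)(=O)OC1=C(C)C=C(O[K])[C@H]2C(C)(C)CCC[C@]12C | intermediate (not isolated)
18 | 7α-hydroxy-6-oxo enol triflate | FC(F)(F)S(=O)(=O)OC1=C(C)[C@H](O)C(=O)[C@H]2C(C)(C)CCC[C@]12C | intermediate
19 | 6β,7α-dihydroxy enol triflate | FC(F)(F)S(=O)(=O)OC1=C(C)[C@H](O)[C@@H](O)[C@H]2C(C)(C)CCC[C@]12C | intermediate
20 | (Z)-3-methylpent-2-en-4-yn-1-ol | OC/C=C(/C)C#C | starting material
21 | TBS ether of 20 | CC(C)(C)[Si](C)(C)OC/C=C(/C)C#C | intermediate
22 | (Z)-TBS ether of 3-methylpenta-2,4-dien-1-ol | CC(C)(C)[Si](C)(C)OC/C=C(/C)C=C | intermediate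
23 | B-[(Z)-5-(TBS-oxy)-3-methylpent-3-enyl]-9-BBN | CC(C)(C)[Si](C)(C)OC/C=C(/C)CCB1C2CCCC1CCC2 | intermediate (not isolated)
24 | (13Z)-15-(TBS-oxy)labda-8,13-diene-6β,7α-diol | CC(C)(C)[Si](C)(C)OC/C=C(/C)CCC1=C(C)[C@H](O)[C@@H](O)[C@H]2C(C)(C)CCC[C@]12C | intermediate
25 | (13Z)-labda-8,13-diene-6β,7α,15-triol | OC/C=C(/C)CCC1=C(C)[C@H](O)[C@@H](O)[C@H]2C(C)(C)CCC[C@]12C | intermediate
26 | (13Z)-labda-8,13-diene-6β,7α,15-triol 7,15-diacetate | CC(=O)OC/C=C(/C)CCC1=C(C)[C@H](OC(C)=O)[C@@H](O)[C@H]2C(C)(C)CCC[C@]12C | target

**Step count and risks**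

Total step count: 16. Longest linear sequence: 14 (steps 1–11 and 14–16; steps 12–13 make the side chain).

Steps most likely to fail:

1. Step 4 (key annulation). What may go wrong: protonation of the enolate before it closes on C1, loss of the formyl group of the β-keto aldehyde by retro-Claisen cleavage in the alcoholic medium, or oligomerisation of acrolein. Fallback, setting out from 5 and returning at 11: the same iron-hydride radical addition is run as a plain reductive olefin coupling on alcohol 5, which has no formyl group to lose (Fe(acac)3, PhSiH3, acrolein, EtOH), to give the hydroxy aldehyde 4-[(1S,6R)-6-(hydroxymethyl)-4,6-dimethyl-5-oxocyclohex-3-en-1-yl]-4-methylpentanal F1. Dess–Martin oxidation of the primary alcohol gives the dialdehyde F2. Piperidinium acetate in warm benzene then forms C1–C2 by intramolecular aldol condensation of the enolisable aldehyde onto the non-enolisable one and gives enal 11 directly.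

2. Step 9 (reductive enolate triflation). What may go wrong: competing 1,2-reduction at the C6 carbonyl, hydride delivery to C8 instead of C7, or incomplete O-sulfonylation of the hindered tetrasubstituted enolate. Fallback, setting out from 13 and returning at 16 (it bypasses steps 8 and 9): γ-deprotonation of enone 13 with KN(SiMe3)2 and O-triflation with Comins' reagent give the dienyl triflate (4aS,8aS)-2,5,5,8a-tetramethyl-4a,5,6,7,8,8a-hexahydronaphthalen-1-yl trifluoromethanesulfonate F3. Dimethyldioxirane epoxidises the more electron-rich distal C6=C7 alkene from the open α face to the 6α,7α-epoxide F4. BF3·OEt2 at −78 °C then effects a Meinwald rearrangement (ionisation of the allylic C7–O bond, 1,2-hydride shift from C6) to the β,γ-unsaturated ketone 16.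

3. Step 10 (C7 hydroxylation). What may go wrong: poor facial selectivity in the oxygen transfer to the nearly planar dienolate, so that the 7β-alcohol forms, or epimerisation of the α-ketol at C7 before reduction. Fallback, setting out from 16 and returning at 19: the same hydroxylation is accepted with the wrong outcome, the 7β-hydroxy epimer of 18, F5, and the C7 centre is then set by substitution. NaBH4 reduces F5 from the α face to the cis-6β,7β-diol F6. Mitsunobu inversion of the allylic C7 alcohol (4-nitrobenzoic acid, PPh3, DIAD; the hindered 6β-OH does not react) gives the 7α-(4-nitrobenzoate) F7. K2CO3 in MeOH at 0 °C cleaves the ester to diol 19.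

**Further compounds**

F1 | step 4 | 4-[(1S,6R)-6-(hydroxymethyl)-4,6-dimethyl-5-oxocyclohex-3-en-1-yl]-4-methylpentanal | O=C1C(C)=CC[C@@H](C(C)(C)CCC=O)[C@]1(C)CO
F2 | step 4 | (1R,6S)-1,3-dimethyl-6-(2-methyl-5-oxopentan-2-yl)-2-oxocyclohex-3-ene-1-carbaldehyde | O=C1C(C)=CC[C@@H](C(C)(C)CCC=O)[C@]1(C)C=O
F3 | step 9 | (4aS,8aS)-2,5,5,8a-tetramethyl-4a,5,6,7,8,8a-hexahydronaphthalen-1-yl trifluoromethanesulfonate (6,8-dienyl triflate) | FC(F)(F)S(=O)(=O)OC1=C(C)C=C[C@H]2C(C)(C)CCC[C@]12C
F4 | step 9 | 6α,7α-epoxide of F3 | FC(F)(F)S(=O)(=O)OC1=C(C)[C@@H]3O[C@@H]3[C@H]2C(C)(C)CCC[C@]12C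
F5 | step 10 | 7β-hydroxy-6-oxo enol triflate (C7 epimer of 18) | FC(F)(F)S(=O)(=O)OC1=C(C)[C@@H](O)C(=O)[C@H]2C(C)(C)CCC[C@]12C
F6 | step 10 | 6β,7β-dihydroxy enol triflate | FC(F)(F)S(=O)(=O)OC1=C(C)[C@@H](O)[C@@H](O)[C@H]2C(C)(C)CCC[C@]12C
F7 | step 10 | 6β-hydroxy-7α-(4-nitrobenzoyloxy) enol triflate | FC(F)(F)S(=O)(=O)OC1=C(C)[C@H](OC(=O)c3ccc(cc3)[N+](=O)[O-])[C@@H](O)[C@H]2C(C)(C)CCC[C@]12C
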